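**Retrosynthetic overview**

1. Feature: number the butenolide O1, C2 (carbonyl), C3 (carbinol side chain, C1'), C4 (Br), C5, exocyclic C6 (CHI). The chain C2–C3–C4–C5–C6, with a carboxyl carbon C7 where iodine sits, is a cis,cis-muconate, the ring-opened form of a 3-alkyl-4,5-dibromocatechol.
2. C6–I comes from C6–CO2H by iododecarboxylation; desilylation at C1' is the last step.
3. The O1–C5 bond comes from a seven-membered muconic anhydride (oxepine-2,7-dione): an alcohol opens it at C7 and the freed C2 carboxylate displaces the C5 bromide (ring contraction 7 to 5).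
4. The anhydride comes from the o-quinone (Baeyer–Villiger), this from the dibromocatechol, and this from bis-allyl-protected 2,3-dihydroxybenzaldehyde; C1' is set by asymmetric transfer hydrogenation of the aryl propyl ketone.
5. Ring order: benzene ring (purchased), then the oxepinedione by oxygen insertion, then the butenolide, the only ring of the target, closed in the key step.

Key step: step 10

Assumption: the target is read as the R carbinol with a Z iodomethylene group (iodine on the side of O1). The Z geometry drawn for ester 18 and acid 19 is the expected one, but the route does not depend on it, because step 12 should be convergent at C5=C6.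

**Route**

Step 1
Reactants: 1 2,3-dihydroxybenzaldehyde; 2 allyl bromide
Product: 3 2,3-bis(allyloxy)benzaldehyde
Conditions: K2CO3, DMF, 50 °C
Reagents that add atoms: allyl bromide, C=CCBr
Why: Williamson etherification of both phenols, which should proceed cleanly because the aldehyde is inert to carbonate and allyl bromide.

Step 2
Reactants: 3 2,3-bis(allyloxy)benzaldehyde; 4 propylmagnesium chloride
Product: 5 rac-1-[2,3-bis(allyloxy)phenyl]butan-1-ol
Conditions: THF, 0 °C; aq. NH4Cl
Reagents that add atoms: propylmagnesium chloride, CCC[Mg]Cl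
Why: Grignard addition to an aryl aldehyde, giving the racemic carbinol whose stereocenter is erased in step 3.

Step 3
Reactants: 5 rac-1-[2,3-bis(allyloxy)phenyl]butan-1-ol
Product: 6 1-[2,3-bis(allyloxy)phenyl]butan-1-one
Conditions: 2-iodoxybenzoic acid (IBX), EtOAc, 75 °C
Reagents that add atoms: none
Why: IBX oxidation of a secondary benzylic alcohol to the ketone, which leaves the allyl ethers untouched.

Step 4
Reactants: 6 1-[2,3-bis(allyloxy)phenyl]butan-1-one
Product: 7 (R)-1-[2,3-bis(allyloxy)phenyl]butan-1-ol
Conditions: RuCl(p-cymene)[(R,R)-TsDPEN] (1 mol%), HCO2H/Et3N (5:2), 30 °C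
Reagents that add atoms: none
Why: Noyori-type asymmetric transfer hydrogenation of an aryl alkyl ketone, in which the (R,R)-ligand should deliver hydride to the face that gives the R carbinol (the sense known for acetophenone-type ketones, the aryl group being held by a CH–π contact with the p-cymene ligand), while the allyl C=C bonds are not reduced.

Step 5
Reactants: 7 (R)-1-[2,3-bis(allyloxy)phenyl]butan-1-ol; 8 tert-butyldimethylsilyl chloride
Product: 9 (R)-{1-[2,3-bis(allyloxy)phenyl]butoxy}(tert-butyl)dimethylsilane
Conditions: imidazole, DMF, rt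
Reagents that add atoms: tert-butyldimethylsilyl chloride, CC(C)(C)[Si](C)(C)Cl
Why: imidazole-promoted silylation of the secondary alcohol, which does not touch the C–O bond at C1' and so keeps the configuration.

Step 6
Reactants: 9 (R)-{1-[2,3-bis(allyloxy)phenyl]butoxy}(tert-butyl)dimethylsilane
Product: 10 (R)-3-[1-(tert-butyldimethylsilyloxy)butyl]benzene-1,2-diol
Conditions: Pd(PPh3)4 (5 mol%), morpholine, degassed THF, rt
Reagents that add atoms: none
Why: Tsuji–Trost deallylation, in which zerovalent palladium ionises each aryl allyl ether to a π-allyl complex and phenoxide and morpholine takes up the allyl group, under neutral conditions that cannot hydrogenolyse or ionise the benzylic silyl ether.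

Step 7
Reactants: 10 (R)-3-[1-(tert-butyldimethylsilyloxy)butyl]benzene-1,2-diol; 11 N-bromosuccinimide
Product: 12 (R)-4,5-dibromo-3-[1-(tert-butyldimethylsilyloxy)butyl]benzene-1,2-diol
Conditions: NBS (2.05 equiv), MeCN, −30 to 0 °C, dark
Reagents that add atoms: N-bromosuccinimide, O=C1CCC(=O)N1Br
Why: electrophilic aromatic bromination in which each bromine should enter para to one hydroxyl (arene C5 para to the C2 hydroxyl, arene C4 para to the C1 hydroxyl) and leave C6, which is only ortho-activated, while NBS releases succinimide and no stoichiometric acid, so the benzylic silyl ether should hold.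

Step 8
Reactants: 12 (R)-4,5-dibromo-3-[1-(tert-butyldimethylsilyloxy)butyl]benzene-1,2-diol
Product: 13 (R)-4,5-dibromo-3-[1-(tert-butyldimethylsilyloxy)butyl]cyclohexa-3,5-diene-1,2-dione
Conditions: NaIO4 on silica gel, CH2Cl2, 0 °C; filtrate used at once
Reagents that add atoms: none
Why: periodate oxidation of a catechol to the o-quinone under neutral, base-free conditions, so that the quinone should not tautomerise at C1' and can go on as a solution.

Step 9
Reactants: 13 (R)-4,5-dibromo-3-[1-(tert-butyldimethylsilyloxy)butyl]cyclohexa-3,5-diene-1,2-dione; 14 3-chloroperbenzoic acid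
Product: 15 (R)-4,5-dibromo-3-[1-(tert-butyldimethylsilyloxy)butyl]oxepine-2,7-dione
Conditions: mCPBA (1.1 equiv), CH2Cl2, 0 °C; then anhydrous KF, filtration
Reagents that add atoms: 3-chloroperbenzoic acid, OOC(=O)c1cccc(Cl)c1
Why: Baeyer–Villiger oxidation of a 1,2-dione, in which the peracid adds to one carbonyl and the neighbouring acyl carbon migrates to oxygen, so that the oxygen is inserted between the two carbonyl carbons and the seven-membered muconic anhydride results, the electron-poor C=C bonds and the silyl ether being inert to the peracid.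

Step 10
Reactants: 15 (R)-4,5-dibromo-3-[1-(tert-butyldimethylsilyloxy)butyl]oxepine-2,7-dione; 16 4-methoxybenzyl alcohol
Product: 18 4-methoxybenzyl (Z)-2-{3-bromo-4-[(R)-1-(tert-butyldimethylsilyloxy)butyl]-5-oxofuran-2(5H)-ylidene}acetate, via muconate half-ester 17 (not isolated)
Conditions: 16 (1.05 equiv), DMAP (0.2 equiv), iPr2NEt (1.5 equiv), CH2Cl2, −40 °C to rt
Reagents that add atoms: 4-methoxybenzyl alcohol, COc1ccc(CO)cc1
Why: Proposed new method: DMAP acyl-transfer catalysis should deliver the alcohol to the C7 carbonyl of the anhydride and release the cis,cis-muconate half-ester 17 as its C2 carboxylate; this oxygen adds to C5, the β-carbon of the C5=C6–C7 acrylate, and the ester enolate so formed expels the C5 bromide (addition–elimination at a vinylic carbon), which makes the O1–C5 bond. The closest known reactions are the alcoholysis of muconic anhydrides to half-esters and the cycloisomerisation of 3-halo-cis,cis-muconates to dienelactones with loss of halide. The butenolide closes in the 5-exo-trig mode, made possible by the cis C3=C4 bond inherited from the arene. No stereocenter is formed and C1' is not involved; the C5=C6 geometry is decided at the enolate stage, where rotation about C5–C6 lets the ester turn away from the C4 bromine, and any E isomer should equilibrate to Z by reversible conjugate addition of DMAP or bromide at C5. The step needs a choice between two carbonyls and between two bromides: the α-branched silyloxybutyl group at C3 shields C2 so that C7 is acylated, and only C5 is both five atoms from the free carboxylate and β to an ester, so the C4 bromide stays.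

Step 11
Reactants: 18 4-methoxybenzyl (Z)-2-{3-bromo-4-[(R)-1-(tert-butyldimethylsilyloxy)butyl]-5-oxofuran-2(5H)-ylidene}acetate
Product: 19 (Z)-2-{3-bromo-4-[(R)-1-(tert-butyldimethylsilyloxy)butyl]-5-oxofuran-2(5H)-ylidene}acetic acid
Conditions: TFA/CH2Cl2 (1:5), anisole, 0 °C
Reagents that add atoms: none
Why: acidolysis of the 4-methoxybenzyl ester through the stabilised benzylic cation, which anisole traps, under brief cold conditions that a hindered secondary silyl ether next to an electron-poor alkene should survive.

Step 12
Reactants: 19 (Z)-2-{3-bromo-4-[(R)-1-(tert-butyldimethylsilyloxy)butyl]-5-oxofuran-2(5H)-ylidene}acetic acid; 20 N-iodosuccinimide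
Product: 21 (R,Z)-4-bromo-3-[1-(tert-butyldimethylsilyloxy)butyl]-5-(iodomethylene)furan-2(5H)-one
Conditions: NIS (1.2 equiv), LiOAc (0.2 equiv), MeCN/H2O (30:1), rt, dark
Reagents that add atoms: N-iodosuccinimide, O=C1CCC(=O)N1I
Why: Hunsdiecker-type halodecarboxylation of an α,β-unsaturated acid with an N-halosuccinimide and catalytic LiOAc, in which the carboxylate-bearing C6 (also the β-carbon of the enol lactone) takes up iodine, the C5 oxocarbenium ion (or β-lactone) can rotate about C5–C6, and loss of CO2 from the rotamer that keeps iodine away from the C4 bromine should give the Z iodide.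

Step 13
Reactants: 21 (R,Z)-4-bromo-3-[1-(tert-butyldimethylsilyloxy)butyl]-5-(iodomethylene)furan-2(5H)-one
Product: 22 (R,Z)-4-bromo-3-(1-hydroxybutyl)-5-(iodomethylene)furan-2(5H)-one
Conditions: HF·pyridine, THF, 0 °C to rt (plastic vessel)
Reagents that add atoms: none
Why: fluoride-driven cleavage of the Si–O bond in an acidic medium, chosen because the bromobutenolide is a Michael acceptor that would not tolerate basic fluoride, with C1' not involved and its R configuration kept.

**Compound list**

1 | 2,3-dihydroxybenzaldehyde | O=Cc1cccc(O)c1O | starting material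
2 | allyl bromide | C=CCBr | starting material
3 | 2,3-bis(allyloxy)benzaldehyde | O=Cc1cccc(OCC=C)c1OCC=C | intermediate
4 | propylmagnesium chloride | CCC[Mg]Cl | starting material
5 | rac-1-[2,3-bis(allyloxy)phenyl]butan-1-ol | CCCC(O)c1cccc(OCC=C)c1OCC=C | intermediate
6 | 1-[2,3-bis(allyloxy)phenyl]butan-1-one | CCCC(=O)c1cccc(OCC=C)c1OCC=C | intermediate
7 | (R)-1-[2,3-bis(allyloxy)phenyl]butan-1-ol | CCC[C@@H](O)c1cccc(OCC=C)c1OCC=C | intermediate
8 | tert-butyldimethylsilyl chloride | CC(C)(C)[Si](C)(C)Cl | starting material
9 | (R)-{1-[2,3-bis(allyloxy)phenyl]butoxy}(tert-butyl)dimethylsilane | CCC[C@@H](O[Si](C)(C)C(C)(C)C)c1cccc(OCC=C)c1OCC=C | intermediate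
10 | (R)-3-[1-(tert-butyldimethylsilyloxy)butyl]benzene-1,2-diol | CCC[C@@H](O[Si](C)(C)C(C)(C)C)c1cccc(O)c1O | intermediate
11 | N-bromosuccinimide | O=C1CCC(=O)N1Br | starting material
12 | (R)-4,5-dibromo-3-[1-(tert-butyldimethylsilyloxy)butyl]benzene-1,2-diol | CCC[C@@H](O[Si](C)(C)C(C)(C)C)c1c(Br)c(Br)cc(O)c1O | intermediate
13 | (R)-4,5-dibromo-3-[1-(tert-butyldimethylsilyloxy)butyl]cyclohexa-3,5-diene-1,2-dione | CCC[C@@H](O[Si](C)(C)C(C)(C)C)C1=C(Br)C(Br)=CC(=O)C1=O | intermediate
14 | 3-chloroperbenzoic acid | OOC(=O)c1cccc(Cl)c1 | starting material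
15 | (R)-4,5-dibromo-3-[1-(tert-butyldimethylsilyloxy)butyl]oxepine-2,7-dione | CCC[C@@H](O[Si](C)(C)C(C)(C)C)C1=C(Br)C(Br)=CC(=O)OC1=O | intermediate
16 | 4-methoxybenzyl alcohol | COc1ccc(CO)cc1 | starting material
17 | 6-(4-methoxybenzyl) hydrogen (2E,4E)-3,4-dibromo-2-[(R)-1-(tert-butyldimethylsilyloxy)butyl]hexa-2,4-dienedioate (cis,cis carbon chain; the E descriptors come from the bromine priorities) | CCC[C@@H](O[Si](C)(C)C(C)(C)C)/C(C(=O)O)=C(Br)/C(Br)=C\C(=O)OCc1ccc(OC)cc1 | intermediate
18 | 4-methoxybenzyl (Z)-2-{3-bromo-4-[(R)-1-(tert-butyldimethylsilyloxy)butyl]-5-oxofuran-2(5H)-ylidene}acetate | CCC[C@@H](O[Si](C)(C)C(C)(C)C)C1=C(Br)/C(=C/C(=O)OCc2ccc(OC)cc2)OC1=O | intermediate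
19 | (Z)-2-{3-bromo-4-[(R)-1-(tert-butyldimethylsilyloxy)butyl]-5-oxofuran-2(5H)-ylidene}acetic acid | CCC[C@@H](O[Si](C)(C)C(C)(C)C)C1=C(Br)/C(=C/C(=O)O)OC1=O | intermediate
20 | N-iodosuccinimide | O=C1CCC(=O)N1I | starting material
21 | (R,Z)-4-bromo-3-[1-(tert-butyldimethylsilyloxy)butyl]-5-(iodomethylene)furan-2(5H)-one | CCC[C@@H](O[Si](C)(C)C(C)(C)C)C1=C(Br)/C(=C/I)OC1=O | intermediate
22 | (R,Z)-4-bromo-3-(1-hydroxybutyl)-5-(iodomethylene)furan-2(5H)-one | CCC[C@@H](O)C1=C(Br)/C(=C/I)OC1=O | target

**Step count**

Total step count: 13. Longest linear sequence: 13 steps (from 1 to 22).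

**Steps most likely to fail**

Step 10. The ring-opened carboxylate may fail to add to C5 in the basic medium, or the amine and alcohol may go on to substitute the C4 bromide of the product. The fallback uses no alcohol and no base. It sets out from anhydride 15, which would be hydrolysed in wet THF to (2E,4E)-3,4-dibromo-2-[(R)-1-(tert-butyldimethylsilyloxy)butyl]hexa-2,4-dienedioic acid F1 (cis,cis carbon chain). The diacid would then be warmed in AcOH buffered with NaOAc, the acid-promoted cycloisomerisation known for 3-halo-cis,cis-muconic acids, which lactonise with loss of hydrogen halide. Attack of the C2 carboxyl on C5 is favoured over the other mode because C4 is flanked by the bulky side chain and would give a tetrasubstituted exocyclic alkene. The sequence returns to the route at acid 19 and bypasses ester 18.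

Step 12. The enol-lactone double bond, deactivated by the lactone and the acid group, may take up iodine from NIS too slowly, so that the acid is recovered or decomposes. The fallback splits halogenation and decarboxylation into two stages. It sets out from acid 19: ICl in CH2Cl2 at −20 °C should add across C5=C6 (iodine to C6, chloride to the oxocarbenium carbon C5) to give 2-{3-bromo-2-chloro-4-[(R)-1-(tert-butyldimethylsilyloxy)butyl]-5-oxo-2,5-dihydrofuran-2-yl}-2-iodoacetic acid F2 as a diastereomer mixture. Et3N in DMF at 0 °C should then cause decarboxylative loss of chloride, the classical dihalide route from unsaturated acids to vinyl halides. It returns to the route at iodide 21.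

Step 7. NBS may oxidise the free catechol in competition with ring substitution, or the second bromine may enter ortho to hydroxyl at C6 (loss of regiocontrol). The fallback brominates before deprotection. It sets out from bis-allyl ether 9: NBS in MeCN at rt should brominate para to each alkoxy group, as 1,2-dialkoxy-3-alkylbenzenes do, and give (R)-{1-[2,3-bis(allyloxy)-5,6-dibromophenyl]butoxy}(tert-butyl)dimethylsilane F3. Deallylation with Pd(PPh3)4 and morpholine at rt, where the hindered aryl bromides should not undergo oxidative addition, returns to the route at dibromocatechol 12.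

**Further compounds**

F1 | step 10 | (2E,4E)-3,4-dibromo-2-[(R)-1-(tert-butyldimethylsilyloxy)butyl]hexa-2,4-dienedioic acid | CCC[C@@H](O[Si](C)(C)C(C)(C)C)/C(C(=O)O)=C(Br)/C(Br)=C\C(=O)O
F2 | step 12 | 2-{3-bromo-2-chloro-4-[(R)-1-(tert-butyldimethylsilyloxy)butyl]-5-oxo-2,5-dihydrofuran-2-yl}-2-iodoacetic acid | CCC[C@@H](O[Si](C)(C)C(C)(C)C)C1=C(Br)C(Cl)(C(I)C(=O)O)OC1=O
F3 | step 7 | (R)-{1-[2,3-bis(allyloxy)-5,6-dibromophenyl]butoxy}(tert-butyl)dimethylsilane | CCC[C@@H](O[Si](C)(C)C(C)(C)C)c1c(Br)c(Br)cc(OCC=C)c1OCC=C
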